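The data stem from a simulated flask with made-up constants, noise included.

In a one-step world the starting material simply turns into product, but the alpha run stops near 72% of its charge, and the theta run, with more protic impurity on a similar charge, near 64%, which is lower. So suppose a second path: each impurity molecule quenches one starting material, at a rate that follows the impurity present.

| flask | starting material | protic impurity | remark | time |
|---|---|---|---|---|
| alpha | 0.0094 M | 5 mM | run made earlier |  |
| gamma | 0.019 M | 5 mM | run made earlier |  |
| zeta | 0.047 M | 5 mM | run made earlier |  |
| theta | 0.010 M | 7.6 mM | run made earlier |  |
| oak | 0.010 M | 5.00 mM |  | 6.0 h |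
| cedar | 0.040 M | 10.0 mM |  | 4.0 h |

| run | time / h | product / % |
|---|---|---|
| alpha | 0.417 | 61 |
| alpha | 1.00 | 68 |
| alpha | 2.00 | 71 |
| alpha | 3.00 | 74 |
| alpha | 4.00 | 72 |
| gamma | 0.333 | 60 |
| gamma | 0.667 | 74 |
| gamma | 1.33 | 76 |
| gamma | 2.00 | 76 |
| gamma | 4.00 | 81 |
| zeta | 0.333 | 64 |
| zeta | 0.667 | 77 |
| zeta | 1.33 | 85 |
| zeta | 2.00 | 85 |
| zeta | 4.00 | 91 |
| theta | 0.333 | 56 |
| theta | 0.667 | 63 |
| theta | 1.33 | 66 |
| theta | 2.00 | 61 |
| theta | 4.00 | 64 |

(readings scatter by 2 percentage points)

- a reading or a percentage of product counts all its forms, free or not

1. the winner by amount of product, in percent of the starting material charged; "neither" if no more than 2 percentage points parts them (oak / cedar / neither)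
2. how much product is there at the end, in percent of the starting material charged: oak
3. how much product is there at the end, in percent of the starting material charged: cedar

The impurity then dies away with product made, not with the clock. Count turnovers: divide the product made by a span, and exp(−turnovers) is the fraction of impurity left. At its last reading alpha shows 6.77 mM of product and 2.63 mM lost; taking that loss as impurity spent, you read 9.06 mM as the span, the product made per turnover. The same reading of theta gives 9.97 mM.

Two extremes can be done in the head. If the impurity stayed at its charge (a pseudo-first-order world), product would take the share span/(span + impurity): oak 64.4%, cedar 47.5%. If the loss equalled the impurity charge, oak would give 50.0% and cedar 75.0%. In this picture the impurity falls and quenches no more than its charge, so you expect each flask to end above both: oak above 64.4%, cedar above 75.0%.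

Now count. Cedar, from its floor, comes to 3.31 turnovers, which reckons 3.65% of its impurity left and gives 75.9%. Oak, corrected once from its floor, comes to 0.823 turnovers, which reckons 43.9% left and gives 72.0%. Alpha's late readings lie within about the scatter of each other, though zeta's last two part by 6 percentage points; you take both times as ends by choice, and oak's lies past any reading. By this count cedar leads by 4 points, more than the margin.

The forecast names cedar, with oak at 72% and cedar at 76%: “Cedar wins, though narrowly”.

The flask gives cedar, crystals counted in: oak 71.2%, cedar 76.1%.

    starting material + protic impurity → quenched substrate (k = 5.70 M⁻¹ min⁻¹)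
    starting material ⇌ product (K = 39.0, k = 0.0750 min⁻¹)
    crystals ⇌ product, rate k3*(cs3 - [product]) while solid is left; crystals form when [product] > cs3 (solubility = 4.50 mM, k = 0.210 min⁻¹)
    starting material ⇌ dormant form (K = 0.670, k = 0.00980 min⁻¹)

Oak's own end, with 46% of its impurity left, reads 9.16 mM of product per turnover. Now take a neighbour flask, oak with 0.013 M of impurity, 1.30 equiv. With alpha's span its floor is 41.1%, and one correction swings up to 52.6%. Counting from midway between them gives 47.5%. The neighbour flask ends at 43.0%, with 57% of its impurity and 0.72% of its starting material left.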